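Late in a run I wanted to know what each unit of starting material had become, so I set up a ledger for it, as the limiting reagent by charge, with partner at 2.50 equivalents.

| flask | starting material | partner | protic impurity | time | remark |
|---|---|---|---|---|---|
| ash | 0.050 M | 0.125 M | 0.0100 M | 4.0 min | everything together in a closed stirred flask, run for 4.0 min |
| cedar | 0.050 M (fed, over 4.00 min) | 0.125 M | 0.0100 M | 4.0 min | all but starting material at the start; starting material goes in evenly over 4.00 min, the run ends at 4.0 min |
| maple | 0.050 M | 0.125 M (fed, over 4.00 min) | 0.0100 M | 4.0 min | all but partner at the start; partner goes in evenly over 4.00 min, the run ends at 4.0 min |
| larch | 0.050 M | 0.125 M | 0.0100 M |  | a single well-mixed tank run continuously and read at steady state, 4.0 min in it on average |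

    partner + intermediate → target (k1 = 2.2 M⁻¹ s⁻¹)
    starting material → intermediate (k2 = 0.098 s⁻¹)
    starting material + protic impurity → quenched substrate (k3 = 1.2 M⁻¹ s⁻¹)
    2 partner → homo product (k4 = 0.77 M⁻¹ s⁻¹)
    starting material + target ⇌ idle adduct, settled at all times (K5 = 450 M⁻¹)

- percent here means starting material units held: one idle adduct counts as two
- what is said of target includes idle adduct
- a doubled species enters its step squared and goes two at a time
- the stated concentrations are those of everything mixed, before any reaction; amounts are the same in each set-up
- the feed brings no volume worth counting
- in an amount of target, one idle adduct counts as one target
- run time (ash): 4.0 min

- order of the set-ups by the amount of intermediate at the outlet or at the end, in percent of the starting material put in, highest first (ash / cedar / maple / larch)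
- amount of intermediate at the outlet or at the end, in percent of the starting material put in, ash
- amount of intermediate at the outlet or at the end, in percent of the starting material put in, cedar
- amount of intermediate at the outlet or at the end, in percent of the starting material put in, maple
- amount of intermediate at the outlet or at the end, in percent of the starting material put in, larch

The idle adduct took no final entry: its step is reversible, and a unit parked there was still to be booked. Starting material had two exits, to intermediate and to quenched substrate. Both are first order in starting material, so at a given level of protic impurity their split does not depend on how much starting material is present. I froze the protic impurity to make quenching pseudo-first-order. At its charge, the quenched share came to 10.9%, but on the whole charge of starting material that equals 54.5% of the impurity charge, so I froze the impurity instead at the midpoint, 72.7% of its charge. This gave 91.8% as the made share, the fraction of consumed starting material that becomes intermediate.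

The last entry divides the made share between target and intermediate, which has no other exit in the scheme. Here my hand reckoning stopped short of figures. Partner has a first half-life of 5.19 s by dimerisation alone at its full charge, shorter than the 7.07 s of starting material by the step to intermediate alone and far shorter than the dosing time. I therefore expected cedar, whose partner stands waiting for a slow feed, to hold the highest intermediate, and maple the lowest.

The forecast agreed on those two ends and gave cedar > ash > larch > maple, with 9% for ash, 29% for cedar, 0.4% for maple and 7.6% for larch. Its grounds for maple were that “maple's fed partner meets a ready pool of intermediate and consumes nearly all of it”.

The simulation gave cedar > ash > larch > maple, with 23.8% for ash, 59.5% for cedar, 0.430% for maple and 7.71% for larch.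

In maple at the end, quenched substrate read 8.45% of the charge against the 8.20% of consumed starting material left by the made share. The neighbouring flask is maple with 0.050 M of partner, or 1.00 equiv, so a fraction of its partner charge equals the same fraction of its starting material. Its partner left 13% unused and 10.6% in homo product, which put 76.3% into target. Subtracting that from the made share, taken on the whole charge although 0.0236% stood unbound and 0.806% in idle adduct, gave 15.5% intermediate, and the neighbouring flask read 14.7%.

(All constants are invented; the flask was simulated.)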